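**Retrosynthetic overview**
1. Glaucolide K ⇐ last-step epoxidation of the (E)-4,5-alkene from the outer ring face; the O-8 methacrylate and the O-1/O-13 acetates are put on just before (epoxide ring formed last).
2. Butenolide ⇐ C-8-hydroxyl-directed syn reduction of a C-6 ketone, then lactonisation onto the cis ester (second ring).
3. Ten-membered ring ⇐ carbonylative Stille macrocyclisation in which carbon monoxide becomes C-6 between vinyl iodide C-5 and vinylstannane C-7 (key step, first ring).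
4. Seco compound ⇐ aldehyde 9 (C-1 to C-5, C-8 to C-10) + linchpin 16 (C-7, C-11 to C-13) made by two successive Br/Mg exchanges on a dibromoacrylate; CBS reduction sets C-8.
5. C-1/C-10 ⇐ catalytic asymmetric (Z)-crotylboration of pent-4-ynal; (E)-C4=C5 and C-15 ⇐ Negishi carboalumination.

Assumption: compounds 1, 2 and 10 are bought; macrocycles are named with germacrane numbering (ring C-1 to C-10, C-11/C-12/C-13 on C-7, C-14 on C-10, C-15 on C-4); TBS = tert-butyldimethylsilyl; (R)-TRIP is taken to shield the same aldehyde face as with simple aldehydes.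

Step 1
Reactants: 1 pent-4-ynal; 2 (Z)-crotylboronic acid pinacol ester
Product: 3 (3S,4S)-3-methyloct-1-en-7-yn-4-ol
Conditions: (R)-TRIP [(R)-3,3'-bis(2,4,6-triisopropylphenyl)-1,1'-binaphthyl-2,2'-diyl hydrogen phosphate] (5 mol%), 4 Å MS, toluene, −30 °C; aq. NaHCO3
Reagents that add atoms: none
Why: Chiral-phosphoric-acid-catalysed asymmetric crotylboration through a closed Zimmerman–Traxler chair, in which the (Z)-crotyl geometry gives the syn methyl/hydroxyl pair and the (R)-acid fixes 4S, so C-10 and C-1 of the target are set together.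

Step 2
Reactants: 3 (3S,4S)-3-methyloct-1-en-7-yn-4-ol
Product: 4 tert-butyldimethyl{[(3S,4S)-3-methyloct-1-en-7-yn-4-yl]oxy}silane
Conditions: TBSOTf, 2,6-lutidine, CH2Cl2, −78 → 0 °C
Reagents that add atoms: tert-butyldimethylsilyl triflate, CC(C)(C)[Si](C)(C)OS(=O)(=O)C(F)(F)F
Why: Standard silylation of a hindered secondary alcohol with the silyl triflate masks O-1 through all organometallic steps.

Step 3
Reactants: 4 tert-butyldimethyl{[(3S,4S)-3-methyloct-1-en-7-yn-4-yl]oxy}silane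
Product: 6 tert-butyl{[(3S,4S,7E)-8-iodo-3,7-dimethylocta-1,7-dien-4-yl]oxy}dimethylsilane, via alkenyldimethylalane 5 (not isolated)
Conditions: AlMe3, Cp2ZrCl2 (25 mol%), CH2Cl2, 0 °C → rt; then I2, THF, −30 °C
Reagents that add atoms: trimethylaluminium, C[Al](C)C; iodine, II
Why: Negishi zirconium-catalysed carboalumination adds methyl and aluminium syn across the terminal alkyne (methyl to the internal carbon) and iodinolysis of the C–Al bond goes with retention, so the (E)-trisubstituted C4=C5 geometry and C-15 are fixed while the slower terminal alkene is untouched.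

Step 4
Reactants: 6 tert-butyl{[(3S,4S,7E)-8-iodo-3,7-dimethylocta-1,7-dien-4-yl]oxy}dimethylsilane
Product: 8 (3S,4S,7E)-4-(TBS-oxy)-8-iodo-3,7-dimethyloct-7-en-1-ol, via B-alkyl-9-BBN adduct 7 (not isolated)
Conditions: 9-BBN, THF, 0 °C → rt; then H2O2, aq. NaOH, 0 °C
Reagents that add atoms: hydrogen peroxide, OO
Why: Anti-Markovnikov hydroboration with the bulky dialkylborane is selective for the monosubstituted alkene over the trisubstituted iodoalkene, and oxidation of the C–B bond gives the primary alcohol whose carbon becomes C-8.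

Step 5
Reactants: 8 (3S,4S,7E)-4-(TBS-oxy)-8-iodo-3,7-dimethyloct-7-en-1-ol
Product: 9 (3S,4S,7E)-4-(TBS-oxy)-8-iodo-3,7-dimethyloct-7-enal
Conditions: Dess–Martin periodinane, NaHCO3, CH2Cl2, rt
Reagents that add atoms: none
Why: Dess–Martin oxidation of a primary alcohol to the aldehyde under buffered conditions leaves the silyl ether, the vinyl iodide and the β-stereocentre alone.

Step 6
Reactants: 10 ethyl 2-(hydroxymethyl)prop-2-enoate
Product: 11 ethyl 2-[(TBS-oxy)methyl]prop-2-enoate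
Conditions: TBSCl, imidazole, CH2Cl2, rt
Reagents that add atoms: tert-butyldimethylsilyl chloride, CC(C)(C)[Si](C)(C)Cl
Why: Routine silylation of the primary alcohol protects the future O-13.

Step 7
Reactants: 11 ethyl 2-[(TBS-oxy)methyl]prop-2-enoate
Product: 13 ethyl 3-(TBS-oxy)-2-oxopropanoate, via ozonide 12 (not isolated)
Conditions: O3, CH2Cl2, −78 °C; then Me2S, −78 °C → rt
Reagents that add atoms: ozone, O=[O+][O-]
Why: Ozonolysis of the 1,1-disubstituted alkene and reductive cleavage of the ozonide give the α-keto ester that carries C-11, C-12 and C-13.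

Step 8
Reactants: 13 ethyl 3-(TBS-oxy)-2-oxopropanoate
Product: 14 ethyl 3,3-dibromo-2-[(TBS-oxy)methyl]prop-2-enoate
Conditions: CBr4, PPh3, CH2Cl2, 0 °C
Reagents that add atoms: carbon tetrabromide, BrC(Br)(Br)Br
Why: Ramirez dibromo-olefination (the first half of a Corey–Fuchs sequence) of the activated ketone by the ylide from CBr4 and PPh3 installs the CBr2 carbon that becomes C-7.

Step 9
Reactants: 14 ethyl 3,3-dibromo-2-[(TBS-oxy)methyl]prop-2-enoate
Product: 16 ethyl (2Z)-3-bromo-2-[(TBS-oxy)methyl]-3-(trimethylstannyl)prop-2-enoate, via magnesium carbenoid 15 (not isolated)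
Conditions: iPrMgCl, THF, −78 °C; then Me3SnCl, −78 → −40 °C
Reagents that add atoms: trimethyltin chloride, C[Sn](C)(C)Cl
Why: Ester-directed bromine–magnesium exchange takes place only at the bromine cis to the ester to give a carbenoid that is configurationally stable at −78 °C, and stannylation with retention places tin cis to the ester, where C-6 will later be attached.

Step 10
Reactants: 16 ethyl (2Z)-3-bromo-2-[(TBS-oxy)methyl]-3-(trimethylstannyl)prop-2-enoate; 9 (3S,4S,7E)-4-(TBS-oxy)-8-iodo-3,7-dimethyloct-7-enal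
Product: 18 ethyl (2Z,6S,7S,10E)-7-(TBS-oxy)-2-[(TBS-oxy)methyl]-4-hydroxy-11-iodo-6,10-dimethyl-3-(trimethylstannyl)undeca-2,10-dienoate (both C-4 epimers), via alkenylmagnesium chloride 17 (not isolated)
Conditions: iPrMgCl·LiCl, THF, −40 °C; then 9, −40 → −10 °C; aq. NH4Cl
Reagents that add atoms: none
Why: A second bromine–magnesium exchange gives the α-stannyl alkenylmagnesium with retention of geometry, and its Grignard addition to aldehyde 9 forms the C-7/C-8 bond trans to the ester (so no lactone can form), giving both C-8 epimers, which converge in steps 11 and 12.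

Step 11
Reactants: 18 ethyl (2Z,6S,7S,10E)-7-(TBS-oxy)-2-[(TBS-oxy)methyl]-4-hydroxy-11-iodo-6,10-dimethyl-3-(trimethylstannyl)undeca-2,10-dienoate
Product: 19 ethyl (2Z,6S,7S,10E)-7-(TBS-oxy)-2-[(TBS-oxy)methyl]-11-iodo-6,10-dimethyl-4-oxo-3-(trimethylstannyl)undeca-2,10-dienoate
Conditions: Dess–Martin periodinane, NaHCO3, CH2Cl2, 0 °C → rt
Reagents that add atoms: none
Why: Dess–Martin oxidation of the secondary allylic alcohol removes the uncontrolled centre and gives the α-stannyl enone needed for reagent-controlled reduction.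

Step 12
Reactants: 19 ethyl (2Z,6S,7S,10E)-7-(TBS-oxy)-2-[(TBS-oxy)methyl]-11-iodo-6,10-dimethyl-4-oxo-3-(trimethylstannyl)undeca-2,10-dienoate
Product: 20 ethyl (2Z,4S,6S,7S,10E)-7-(TBS-oxy)-2-[(TBS-oxy)methyl]-4-hydroxy-11-iodo-6,10-dimethyl-3-(trimethylstannyl)undeca-2,10-dienoate
Conditions: (R)-2-methyl-CBS-oxazaborolidine (0.5 equiv), catecholborane, toluene, −78 °C
Reagents that add atoms: none
Why: Corey–Bakshi–Shibata reduction, in which the tetrasubstituted α-stannyl alkenyl group is the large substituent and the CH2 group the small one, so the (R)-catalyst gives the 4S alcohol (C-8 of the target) as an α-bromo or α-stannyl enone normally does.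

Step 13
Reactants: 20 ethyl (2Z,4S,6S,7S,10E)-7-(TBS-oxy)-2-[(TBS-oxy)methyl]-4-hydroxy-11-iodo-6,10-dimethyl-3-(trimethylstannyl)undeca-2,10-dienoate
Product: 21 ethyl (1S,8S,10S,4E,7(11)Z)-1,13-bis(TBS-oxy)-8-hydroxy-6-oxogermacra-4,7(11)-dien-12-oate
Conditions: Pd2(dba)3 (10 mol%), AsPh3 (40 mol%), CuI (20 mol%), CO (1 atm), NMP, 50 °C, syringe-pump addition to 1 mM, no base
Reagents that add atoms: carbon monoxide, [C-]#[O+]
Why: Proposed new method: zerovalent palladium inserts into the C–I bond, CO insertion gives an acylpalladium, and copper-assisted intramolecular transmetalation with the cis-ester alkenylstannane followed by reductive elimination closes the ten-membered ring with CO as C-6 and with retention of both alkene geometries, direct coupling being disfavoured because it would give a strained nine-membered diene, the closest known reaction being the carbonylative Stille ring closure of alkenyl halide or triflate/alkenylstannane pairs to macrocyclic dienones.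

Step 14
Reactants: 21 ethyl (1S,8S,10S,4E,7(11)Z)-1,13-bis(TBS-oxy)-8-hydroxy-6-oxogermacra-4,7(11)-dien-12-oate
Product: 23 (1S,6R,8S,10S,4E)-1,13-bis(TBS-oxy)-8-hydroxygermacra-4,7(11)-dien-12,6-olide, via hydroxy ester 22 (not isolated)
Conditions: Et2BOMe, NaBH4, THF/MeOH (4:1), −78 °C; AcOH, MeOH; then PPTS (cat.), CH2Cl2, rt
Reagents that add atoms: none
Why: Narasaka–Prasad reduction, in which the C-8 hydroxyl and the C-6 ketone sit in a six-membered boron chelate and external hydride gives the 1,3-syn diol (6R by CIP here, the configuration of the target), after which the new hydroxyl closes onto the cis ethyl ester to form the butenolide.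

Step 15
Reactants: 23 (1S,6R,8S,10S,4E)-1,13-bis(TBS-oxy)-8-hydroxygermacra-4,7(11)-dien-12,6-olide
Product: 24 (1S,6R,8S,10S,4E)-1,13-bis(TBS-oxy)-8-(methacryloyloxy)germacra-4,7(11)-dien-12,6-olide
Conditions: methacrylic anhydride, i-Pr2NEt, DMAP (cat.), CH2Cl2, 0 °C
Reagents that add atoms: methacrylic anhydride, C=C(C)C(=O)OC(=O)C(C)=C
Why: DMAP-catalysed acylation of the only free hydroxyl installs the C-8 ester at low temperature so that the butenolide γ-centre is not epimerised.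

Step 16
Reactants: 24 (1S,6R,8S,10S,4E)-1,13-bis(TBS-oxy)-8-(methacryloyloxy)germacra-4,7(11)-dien-12,6-olide
Product: 25 (1S,6R,8S,10S,4E)-1,13-dihydroxy-8-(methacryloyloxy)germacra-4,7(11)-dien-12,6-olide
Conditions: HF·pyridine, pyridine, THF, 0 °C → rt
Reagents that add atoms: none
Why: Fluoride-mediated cleavage of both silyl ethers under buffered, non-basic conditions spares the esters and the lactone and is done before the acid-sensitive epoxide exists.

Step 17
Reactants: 25 (1S,6R,8S,10S,4E)-1,13-dihydroxy-8-(methacryloyloxy)germacra-4,7(11)-dien-12,6-olide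
Product: 26 (1S,6R,8S,10S,4E)-1,13-diacetoxy-8-(methacryloyloxy)germacra-4,7(11)-dien-12,6-olide
Conditions: Ac2O, pyridine, DMAP (cat.), CH2Cl2, 0 °C
Reagents that add atoms: acetic anhydride, CC(=O)OC(C)=O
Why: One acetylation esterifies the primary C-13 and the secondary C-1 hydroxyl together, which is why both were carried as the same silyl ether.

Step 18
Reactants: 26 (1S,6R,8S,10S,4E)-1,13-diacetoxy-8-(methacryloyloxy)germacra-4,7(11)-dien-12,6-olide
Product: 27 glaucolide K, (1S,4R,5R,6S,8S,10S)-1,13-diacetoxy-4,5-epoxy-8-(methacryloyloxy)germacr-7(11)-en-12,6-olide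
Conditions: mCPBA, NaHCO3, CH2Cl2, 0 °C
Reagents that add atoms: 3-chloroperbenzoic acid, OOC(=O)c1cccc(Cl)c1
Why: Prilezhaev epoxidation is chemoselective for the only electron-rich alkene, keeps the E geometry, and attacks the outer face of the ring alkene, which in the conformer with H-6 in the alkene plane (A1,3 strain with the C-15 methyl) is the face carrying O-6, giving the 4R,5R epoxide.

**Compound list**
1 | pent-4-ynal | C#CCCC=O | starting material
2 | (Z)-crotylboronic acid pinacol ester | C/C=C\CB1OC(C)(C)C(C)(C)O1 | starting material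
3 | (3S,4S)-3-methyloct-1-en-7-yn-4-ol | C=C[C@H](C)[C@@H](O)CCC#C | intermediate
4 | tert-butyldimethyl{[(3S,4S)-3-methyloct-1-en-7-yn-4-yl]oxy}silane | C=C[C@H](C)[C@@H](O[Si](C)(C)C(C)(C)C)CCC#C | intermediate
5 | dimethyl[(1E,5S,6S)-5-(TBS-oxy)-2,6-dimethylocta-1,7-dien-1-yl]alane | C=C[C@H](C)[C@@H](O[Si](C)(C)C(C)(C)C)CC/C(C)=C/[Al](C)C | intermediate
6 | tert-butyl{[(3S,4S,7E)-8-iodo-3,7-dimethylocta-1,7-dien-4-yl]oxy}dimethylsilane | C=C[C@H](C)[C@@H](O[Si](C)(C)C(C)(C)C)CC/C(C)=C/I | intermediate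
7 | 9-[(3S,4S,7E)-4-(TBS-oxy)-8-iodo-3,7-dimethyloct-7-en-1-yl]-9-borabicyclo[3.3.1]nonane | C1CCC2CCCC1B2CC[C@H](C)[C@@H](O[Si](C)(C)C(C)(C)C)CC/C(C)=C/I | intermediate
8 | (3S,4S,7E)-4-(TBS-oxy)-8-iodo-3,7-dimethyloct-7-en-1-ol | OCC[C@H](C)[C@@H](O[Si](C)(C)C(C)(C)C)CC/C(C)=C/I | intermediate
9 | (3S,4S,7E)-4-(TBS-oxy)-8-iodo-3,7-dimethyloct-7-enal | O=CC[C@H](C)[C@@H](O[Si](C)(C)C(C)(C)C)CC/C(C)=C/I | intermediate
10 | ethyl 2-(hydroxymethyl)prop-2-enoate | C=C(CO)C(=O)OCC | starting material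
11 | ethyl 2-[(TBS-oxy)methyl]prop-2-enoate | C=C(CO[Si](C)(C)C(C)(C)C)C(=O)OCC | intermediate
12 | ethyl 3-[(TBS-oxy)methyl]-1,2,4-trioxolane-3-carboxylate (racemic ozonide) | CCOC(=O)C1(CO[Si](C)(C)C(C)(C)C)OCOO1 | intermediate
13 | ethyl 3-(TBS-oxy)-2-oxopropanoate | CCOC(=O)C(=O)CO[Si](C)(C)C(C)(C)C | intermediate
14 | ethyl 3,3-dibromo-2-[(TBS-oxy)methyl]prop-2-enoate | CCOC(=O)C(CO[Si](C)(C)C(C)(C)C)=C(Br)Br | intermediate
15 | ethyl (2E)-3-bromo-3-(chloromagnesio)-2-[(TBS-oxy)methyl]prop-2-enoate (Mg cis to ester) | CCOC(=O)/C(CO[Si](C)(C)C(C)(C)C)=C(/Br)[Mg]Cl | intermediate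
16 | ethyl (2Z)-3-bromo-2-[(TBS-oxy)methyl]-3-(trimethylstannyl)prop-2-enoate (Sn cis to ester) | CCOC(=O)/C(CO[Si](C)(C)C(C)(C)C)=C(/Br)[Sn](C)(C)C | intermediate
17 | ethyl (2Z)-3-(chloromagnesio)-2-[(TBS-oxy)methyl]-3-(trimethylstannyl)prop-2-enoate | CCOC(=O)/C(CO[Si](C)(C)C(C)(C)C)=C(/[Mg]Cl)[Sn](C)(C)C | intermediate
18 | ethyl (2Z,6S,7S,10E)-7-(TBS-oxy)-2-[(TBS-oxy)methyl]-4-hydroxy-11-iodo-6,10-dimethyl-3-(trimethylstannyl)undeca-2,10-dienoate (C-4 epimers) | CCOC(=O)/C(CO[Si](C)(C)C(C)(C)C)=C(/C(O)C[C@H](C)[C@@H](O[Si](C)(C)C(C)(C)C)CC/C(C)=C/I)[Sn](C)(C)C | intermediate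
19 | ethyl (2Z,6S,7S,10E)-7-(TBS-oxy)-2-[(TBS-oxy)methyl]-11-iodo-6,10-dimethyl-4-oxo-3-(trimethylstannyl)undeca-2,10-dienoate | CCOC(=O)/C(CO[Si](C)(C)C(C)(C)C)=C(/C(=O)C[C@H](C)[C@@H](O[Si](C)(C)C(C)(C)C)CC/C(C)=C/I)[Sn](C)(C)C | intermediate
20 | ethyl (2Z,4S,6S,7S,10E)-7-(TBS-oxy)-2-[(TBS-oxy)methyl]-4-hydroxy-11-iodo-6,10-dimethyl-3-(trimethylstannyl)undeca-2,10-dienoate | CCOC(=O)/C(CO[Si](C)(C)C(C)(C)C)=C(/[C@@H](O)C[C@H](C)[C@@H](O[Si](C)(C)C(C)(C)C)CC/C(C)=C/I)[Sn](C)(C)C | intermediate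
21 | ethyl (1S,8S,10S,4E,7(11)Z)-1,13-bis(TBS-oxy)-8-hydroxy-6-oxogermacra-4,7(11)-dien-12-oate | O[C@H]1C[C@H](C)[C@@H](O[Si](C)(C)C(C)(C)C)CC/C(C)=C/C(=O)/C1=C(/CO[Si](C)(C)C(C)(C)C)C(=O)OCC | intermediate
22 | ethyl (1S,6R,8S,10S,4E,7(11)Z)-1,13-bis(TBS-oxy)-6,8-dihydroxygermacra-4,7(11)-dien-12-oate | O[C@H]1C[C@H](C)[C@@H](O[Si](C)(C)C(C)(C)C)CC/C(C)=C/[C@@H](O)/C1=C(/CO[Si](C)(C)C(C)(C)C)C(=O)OCC | intermediate
23 | (1S,6R,8S,10S,4E)-1,13-bis(TBS-oxy)-8-hydroxygermacra-4,7(11)-dien-12,6-olide | O[C@H]1C[C@H](C)[C@@H](O[Si](C)(C)C(C)(C)C)CC/C(C)=C/[C@H]2OC(=O)C(CO[Si](C)(C)C(C)(C)C)=C12 | intermediate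
24 | (1S,6R,8S,10S,4E)-1,13-bis(TBS-oxy)-8-(methacryloyloxy)germacra-4,7(11)-dien-12,6-olide | C=C(C)C(=O)O[C@H]1C[C@H](C)[C@@H](O[Si](C)(C)C(C)(C)C)CC/C(C)=C/[C@H]2OC(=O)C(CO[Si](C)(C)C(C)(C)C)=C12 | intermediate
25 | (1S,6R,8S,10S,4E)-1,13-dihydroxy-8-(methacryloyloxy)germacra-4,7(11)-dien-12,6-olide | C=C(C)C(=O)O[C@H]1C[C@H](C)[C@@H](O)CC/C(C)=C/[C@H]2OC(=O)C(CO)=C12 | intermediate
26 | (1S,6R,8S,10S,4E)-1,13-diacetoxy-8-(methacryloyloxy)germacra-4,7(11)-dien-12,6-olide | C=C(C)C(=O)O[C@H]1C[C@H](C)[C@@H](OC(C)=O)CC/C(C)=C/[C@H]2OC(=O)C(COC(C)=O)=C12 | intermediate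
27 | glaucolide K | C=C(C)C(=O)O[C@H]1C[C@H](C)[C@@H](OC(C)=O)CC[C@@]2(C)O[C@@H]2[C@H]2OC(=O)C(COC(C)=O)=C12 | target

**Totals and risk**
Total step count: 18. Longest linear sequence: 14 steps (steps 1–5, then 10–18); the linchpin branch is steps 6–9.

The three steps most likely to fail:

Step 13 (carbonylative ring closure). The hindered, electron-poor stannane may transmetalate too slowly, so that direct coupling or attack of the free C-8 hydroxyl on the acylpalladium wins. The fallback puts CO between the fragments first and closes the ring at C-7/C-8; it sets out from 6 and 16 and comes back at 23. Vinyl iodide 6 and stannane 16 are joined by an intermolecular carbonylative Stille coupling (Pd2(dba)3, AsPh3, CuI, CO) to the acyclic bromo dienone F1. (S)-2-Methyl-CBS-oxazaborolidine and catecholborane reduce this α-bromo enone under reagent control to the hydroxy ester F2, which lactonises to the bromobutenolide F3. Hydroboration with 9-BBN gives the B-alkyl-9-BBN adduct F4 and buffered oxidation the primary alcohol F5; Dess–Martin oxidation gives the aldehyde F6. An intramolecular Nozaki–Hiyama–Kishi reaction (CrCl2, NiCl2 cat., DMSO, high dilution) between the bromobutenolide carbon and the aldehyde then closes the ten-membered ring to 23, whose 8S epimer is separated from the 8R epimer.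

Step 14 (C-6 configuration). Chelate control across the sp2 carbon C-7 inside a ten-membered ring may be weak. The fallback replaces substrate direction by reagent control; it sets out from 21 and comes back at 24. Ketone 21 is first esterified with methacrylic anhydride to the keto methacrylate F7. (S)-2-Methyl-CBS-oxazaborolidine and catecholborane (tetrasubstituted alkenyl group as the large substituent) then reduce the C-6 ketone to the hydroxy ester F8, which lactonises to 24.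

Step 18 (face of epoxidation). If the peracid attacks the other face of the ring alkene, the halohydrin route delivers oxygen to the face opposite the electrophile; it sets out from 26 and comes back at 27. NBS in aqueous THF adds bromine from the exposed face and water at the tertiary C-4 from the other face to give the bromohydrin F9. Ag2O in CH2Cl2 then closes the epoxide with inversion at C-5 to give 27.

**Further compounds**
F1 | step 13 | ethyl (2E,5E,9S,10S)-3-bromo-9-(TBS-oxy)-2-[(TBS-oxy)methyl]-6,10-dimethyl-4-oxododeca-2,5,11-trienoate | C=C[C@H](C)[C@@H](O[Si](C)(C)C(C)(C)C)CC/C(C)=C/C(=O)C(/Br)=C(/CO[Si](C)(C)C(C)(C)C)C(=O)OCC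
F2 | step 13 | ethyl (2E,4R,5E,9S,10S)-3-bromo-9-(TBS-oxy)-2-[(TBS-oxy)methyl]-4-hydroxy-6,10-dimethyldodeca-2,5,11-trienoate | C=C[C@H](C)[C@@H](O[Si](C)(C)C(C)(C)C)CC/C(C)=C/[C@@H](O)C(/Br)=C(/CO[Si](C)(C)C(C)(C)C)C(=O)OCC
F3 | step 13 | (5R)-4-bromo-3-[(TBS-oxy)methyl]-5-[(1E,5S,6S)-5-(TBS-oxy)-2,6-dimethylocta-1,7-dien-1-yl]furan-2(5H)-one | C=C[C@H](C)[C@@H](O[Si](C)(C)C(C)(C)C)CC/C(C)=C/[C@H]1OC(=O)C(CO[Si](C)(C)C(C)(C)C)=C1Br
F4 | step 13 | 9-{(3S,4S,7E)-8-[(2R)-3-bromo-4-[(TBS-oxy)methyl]-5-oxo-2,5-dihydrofuran-2-yl]-4-(TBS-oxy)-3,7-dimethyloct-7-en-1-yl}-9-borabicyclo[3.3.1]nonane | C1CCC2CCCC1B2CC[C@H](C)[C@@H](O[Si](C)(C)C(C)(C)C)CC/C(C)=C/[C@H]1OC(=O)C(CO[Si](C)(C)C(C)(C)C)=C1Br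
F5 | step 13 | (5R)-4-bromo-3-[(TBS-oxy)methyl]-5-[(1E,5S,6S)-5-(TBS-oxy)-8-hydroxy-2,6-dimethyloct-1-en-1-yl]furan-2(5H)-one | OCC[C@H](C)[C@@H](O[Si](C)(C)C(C)(C)C)CC/C(C)=C/[C@H]1OC(=O)C(CO[Si](C)(C)C(C)(C)C)=C1Br
F6 | step 13 | (3S,4S,7E)-8-[(2R)-3-bromo-4-[(TBS-oxy)methyl]-5-oxo-2,5-dihydrofuran-2-yl]-4-(TBS-oxy)-3,7-dimethyloct-7-enal | O=CC[C@H](C)[C@@H](O[Si](C)(C)C(C)(C)C)CC/C(C)=C/[C@H]1OC(=O)C(CO[Si](C)(C)C(C)(C)C)=C1Br
F7 | step 14 | ethyl (1S,8S,10S,4E,7(11)Z)-1,13-bis(TBS-oxy)-8-(methacryloyloxy)-6-oxogermacra-4,7(11)-dien-12-oate | C=C(C)C(=O)O[C@H]1C[C@H](C)[C@@H](O[Si](C)(C)C(C)(C)C)CC/C(C)=C/C(=O)/C1=C(/CO[Si](C)(C)C(C)(C)C)C(=O)OCC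
F8 | step 14 | ethyl (1S,6R,8S,10S,4E,7(11)E)-1,13-bis(TBS-oxy)-6-hydroxy-8-(methacryloyloxy)germacra-4,7(11)-dien-12-oate | C=C(C)C(=O)O[C@H]1C[C@H](C)[C@@H](O[Si](C)(C)C(C)(C)C)CC/C(C)=C/[C@@H](O)/C1=C(/CO[Si](C)(C)C(C)(C)C)C(=O)OCC
F9 | step 18 | (1S,4R,5S,6S,8S,10S)-1,13-diacetoxy-5-bromo-4-hydroxy-8-(methacryloyloxy)germacr-7(11)-en-12,6-olide | C=C(C)C(=O)O[C@H]1C[C@H](C)[C@@H](OC(C)=O)CC[C@@](C)(O)[C@@H](Br)[C@H]2OC(=O)C(COC(C)=O)=C12
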